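**Plan**
- Retrosynthesis cuts the four aryl methyl ethers first, then the flavone pyranone at O1–C2 and C4–C4a (phenol plus 3-(4-methoxyphenyl)propiolate), then the coumarin lactone at O1–C2 and C3–C4 (salicylaldehyde plus a two-carbon ylide).
- The last cut opens the coumarin benzene ring at C5–C6 and C4a–C8a. Enabling feature: coumarin C6 (aryl), C7 (O), C8 (H) and C8a (O) are a 4-aryl-1,3-dioxygenated butadiene, and C5–C4a with the carbon that becomes C4 are methyl propiolate.
- Forward: 2-hydroxy-4,6-dimethoxybenzaldehyde (future flavone ring A) is homologated to the silyloxydiene. Rings then arise in the order coumarin benzene ring (Diels–Alder), coumarin lactone (Wittig–lactonisation), flavone pyranone (oxa-Michael, Friedel–Crafts), before global demethylation.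
- Stereochemistry: the target has no stereocentre, the two sp3 carbons of the cycloadduct vanish on aromatisation, and the biaryl axis is not a specified stereoelement.

Key step: step 6

Assumption: on acidic work-up the methyl trimethylsilyl ketal carbon of the cycloadduct is taken to keep its silylated oxygen and lose methanol, as mixed vinylketene acetals do when they deliver ortho-hydroxy arenes, so the benzoate is carried on as the free 2-hydroxy compound.

**Route**

Step 1
Reactants: 1 2-hydroxy-4,6-dimethoxybenzaldehyde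
Product: 2 2-(benzyloxy)-4,6-dimethoxybenzaldehyde
Conditions: BnBr, K2CO3, DMF, 60 °C
Reagents that add atoms: benzyl bromide, BrCc1ccccc1
Why: Williamson etherification of the phenoxide installs a benzyl ether that BCl3 can later remove without touching the methyl ethers.

Step 2
Reactants: 2 2-(benzyloxy)-4,6-dimethoxybenzaldehyde
Product: 4 [2-(benzyloxy)-4,6-dimethoxyphenyl]acetaldehyde, via enol ether 3 (not isolated)
Conditions: MeOCH2PPh3Cl, KOtBu, THF, 0 °C to rt; then 2 M aq. HCl, THF, 50 °C
Reagents that add atoms: (methoxymethyl)triphenylphosphonium chloride, COC[P+](c1ccccc1)(c1ccccc1)c1ccccc1.[Cl-]; water, O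
Why: Wittig methoxymethylenation with a small unstabilised ylide, followed by acid hydrolysis of the enol ether, is the standard one-carbon homologation of a hindered aryl aldehyde.

Step 3
Reactants: 4 [2-(benzyloxy)-4,6-dimethoxyphenyl]acetaldehyde; 5 methyl diazoacetate
Product: 6 methyl 4-[2-(benzyloxy)-4,6-dimethoxyphenyl]-3-oxobutanoate
Conditions: SnCl2 (10 mol %), CH2Cl2, rt
Reagents that add atoms: none
Why: Roskamp reaction, in which Lewis acid promoted addition of the diazo ester to the aldehyde and a 1,2-hydride shift with loss of dinitrogen give the β-keto ester directly.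

Step 4
Reactants: 6 methyl 4-[2-(benzyloxy)-4,6-dimethoxyphenyl]-3-oxobutanoate
Product: 7 methyl (2E)-4-[2-(benzyloxy)-4,6-dimethoxyphenyl]-3-methoxybut-2-enoate
Conditions: HC(OMe)3, H2SO4 (cat.), MeOH, rt
Reagents that add atoms: trimethyl orthoformate, COC(OC)OC
Why: Acid-catalysed ketalisation–elimination, as used to make methyl 3-methoxycrotonate, should give the ester-conjugated E enol ether as the thermodynamic product, and any deconjugated isomer would lead to the same dienolate in step 5.

Step 5
Reactants: 7 methyl (2E)-4-[2-(benzyloxy)-4,6-dimethoxyphenyl]-3-methoxybut-2-enoate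
Product: 8 {[(1Z,3Z)-4-[2-(benzyloxy)-4,6-dimethoxyphenyl]-1,3-dimethoxybuta-1,3-dien-1-yl]oxy}trimethylsilane
Conditions: LiN(iPr)2 (commercial solution), THF, −78 °C; Me3SiCl, −78 °C to rt; used crude
Reagents that add atoms: chlorotrimethylsilane, C[Si](C)(C)Cl
Why: γ-Deprotonation at the benzylic CH2 of the vinylogous carbonate and O-silylation of the dienolate follow the standard preparation of 1,3-dimethoxy-1-(trimethylsilyloxy)butadiene, with the aryl group expected trans to C2 on the new C3=C4 bond so that the s-cis conformer stays accessible.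

Step 6
Reactants: 8 {[(1Z,3Z)-4-[2-(benzyloxy)-4,6-dimethoxyphenyl]-1,3-dimethoxybuta-1,3-dien-1-yl]oxy}trimethylsilane; 9 methyl propiolate
Product: 11 methyl 5-[2-(benzyloxy)-4,6-dimethoxyphenyl]-2-hydroxy-4-methoxybenzoate, via cycloadduct 10 (not isolated)
Conditions: methyl propiolate (excess), toluene, 80 to 110 °C; then 1 M aq. HCl, THF, rt
Reagents that add atoms: none
Why: A concerted but asynchronous (4+2) cycloaddition of the electron-rich vinylketene acetal with the alkynoate is expected, the known Diels–Alder route from 1,3-dioxygenated silyloxydienes to resorcylates. The six-membered carbocycle closes by cycloaddition, which forms the future coumarin bonds C5–C6 (aryl-bearing diene terminus to the propiolate β-carbon) and C4a–C8a (ketene acetal carbon to the α-carbon). Acid then aromatises 1,4-cyclohexadiene 10: the methyl silyl ketal gives up methanol and its silyl group and the doubly allylic benzylic hydrogen is lost, so the oxygen next to the ester emerges as a free phenol. The two sp3 carbons of 10 are erased, so no stereocontrol is required. The selectivity needed is regiochemical and is secured by matched polarisation, since the 1,1-dioxygen and 3-methoxy groups both make the aryl-bearing C4 the nucleophilic terminus, which pairs with the unhindered electrophilic β-carbon of the propiolate and places the ester ortho to the new phenol. Because the diene already carries the full C6-to-C8a pattern including the hindered aryl group, the tri-ortho-substituted biaryl bond never has to be made by coupling.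

Step 7
Reactants: 11 methyl 5-[2-(benzyloxy)-4,6-dimethoxyphenyl]-2-hydroxy-4-methoxybenzoate
Product: 12 4-[2-(benzyloxy)-4,6-dimethoxyphenyl]-2-(hydroxymethyl)-5-methoxyphenol
Conditions: LiAlH4, THF, 0 °C to rt; aq. potassium sodium tartrate (KNaC4H4O6) work-up
Reagents that add atoms: none
Why: Hydride reduction of a salicylate ester to the salicyl alcohol is standard, and a non-acidic work-up should avoid ionisation of the electron-rich benzylic alcohol.

Step 8
Reactants: 12 4-[2-(benzyloxy)-4,6-dimethoxyphenyl]-2-(hydroxymethyl)-5-methoxyphenol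
Product: 13 5-[2-(benzyloxy)-4,6-dimethoxyphenyl]-2-hydroxy-4-methoxybenzaldehyde
Conditions: MnO2 (activated, excess), CH2Cl2, rt
Reagents that add atoms: none
Why: Selective benzylic alcohol oxidation by MnO2 should stop at the aldehyde, which is stabilised by its hydrogen bond to the ortho phenol.

Step 9
Reactants: 13 5-[2-(benzyloxy)-4,6-dimethoxyphenyl]-2-hydroxy-4-methoxybenzaldehyde
Product: 15 6-[2-(benzyloxy)-4,6-dimethoxyphenyl]-7-methoxy-2H-chromen-2-one, via cinnamate 14 (not isolated)
Conditions: Ph3P=CHCO2Et, PhNEt2, reflux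
Reagents that add atoms: ethyl (triphenylphosphoranylidene)acetate, CCOC(=O)C=P(c1ccccc1)(c1ccccc1)c1ccccc1
Why: Wittig olefination of the salicylaldehyde followed, in boiling N,N-diethylaniline, by E-to-Z isomerisation and lactonisation with loss of ethanol is the established one-pot coumarin synthesis from o-hydroxybenzaldehydes.

Step 10
Reactants: 15 6-[2-(benzyloxy)-4,6-dimethoxyphenyl]-7-methoxy-2H-chromen-2-one
Product: 16 6-(2-hydroxy-4,6-dimethoxyphenyl)-7-methoxy-2H-chromen-2-one
Conditions: BCl3, C6HMe5, CH2Cl2, −78 °C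
Reagents that add atoms: none
Why: Lewis acid debenzylation with pentamethylbenzene as benzyl cation scavenger should cleave the aryl benzyl ether at low temperature while sparing the aryl methyl ethers and the coumarin double bond, which hydrogenolysis would endanger.

Step 11
Reactants: 17 3-(4-methoxyphenyl)prop-2-ynoic acid
Product: 18 methyl 3-(4-methoxyphenyl)prop-2-ynoate
Conditions: MeI, K2CO3, DMF, rt
Reagents that add atoms: iodomethane, CI
Why: Carboxylate O-alkylation at room temperature esterifies the acid without the heat or strong acid that could decarboxylate or hydrate an arylpropiolic acid.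

Step 12
Reactants: 16 6-(2-hydroxy-4,6-dimethoxyphenyl)-7-methoxy-2H-chromen-2-one; 18 methyl 3-(4-methoxyphenyl)prop-2-ynoate
Product: 19 methyl (2Z)-3-[3,5-dimethoxy-2-(7-methoxy-2-oxo-2H-chromen-6-yl)phenoxy]-3-(4-methoxyphenyl)prop-2-enoate
Conditions: K2CO3, DMF, 80 °C
Reagents that add atoms: none
Why: Base-mediated oxa-Michael addition of the phenoxide to the arylpropiolate, the first stage of the Ruhemann flavone synthesis, should give the β-aryloxycinnamate with the aryloxy group cis to the ester by anti addition, and the coumarin lactone tolerates anhydrous carbonate.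

Step 13
Reactants: 19 methyl (2Z)-3-[3,5-dimethoxy-2-(7-methoxy-2-oxo-2H-chromen-6-yl)phenoxy]-3-(4-methoxyphenyl)prop-2-enoate
Product: 20 5,7-dimethoxy-8-(7-methoxy-2-oxo-2H-chromen-6-yl)-2-(4-methoxyphenyl)-4H-chromen-4-one
Conditions: P2O5/MeSO3H (Eaton's reagent), 70 °C
Reagents that add atoms: none
Why: Intramolecular Friedel–Crafts acylation by the acid-activated ester closes the six-membered pyranone onto the only free carbon ortho to the aryl ether oxygen, a position activated by three oxygen substituents, and the tether guarantees that the coumarinyl group ends at flavone C8.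

Step 14
Reactants: 20 5,7-dimethoxy-8-(7-methoxy-2-oxo-2H-chromen-6-yl)-2-(4-methoxyphenyl)-4H-chromen-4-one
Product: 21 5,7-dihydroxy-8-(7-hydroxy-2-oxo-2H-chromen-6-yl)-2-(4-hydroxyphenyl)-4H-chromen-4-one
Conditions: BBr3 (excess), CH2Cl2, −78 °C to rt; MeOH then H2O quench
Reagents that add atoms: none
Why: Lewis acid ether cleavage by BBr3 should remove all four aryl methyl ethers while the lactone and pyranone survive, and anhydrous conditions at or below room temperature avoid the hot protic acid that opens the pyranone and lets the aryl group migrate from C8 to C6 (Wessely–Moser isomerisation).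

**Compound list**

1 | 2-hydroxy-4,6-dimethoxybenzaldehyde | COc1cc(O)c(C=O)c(OC)c1 | starting material
2 | 2-(benzyloxy)-4,6-dimethoxybenzaldehyde | COc1cc(OCc2ccccc2)c(C=O)c(OC)c1 | intermediate
3 | 1-(benzyloxy)-3,5-dimethoxy-2-(2-methoxyethenyl)benzene (mixture of E and Z isomers, not isolated) | COC=Cc1c(OC)cc(OC)cc1OCc1ccccc1 | intermediate
4 | [2-(benzyloxy)-4,6-dimethoxyphenyl]acetaldehyde | O=CCc1c(OC)cc(OC)cc1OCc1ccccc1 | intermediate
5 | methyl diazoacetate | COC(=O)C=[N+]=[N-] | starting material
6 | methyl 4-[2-(benzyloxy)-4,6-dimethoxyphenyl]-3-oxobutanoate | COC(=O)CC(=O)Cc1c(OC)cc(OC)cc1OCc1ccccc1 | intermediate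
7 | methyl (2E)-4-[2-(benzyloxy)-4,6-dimethoxyphenyl]-3-methoxybut-2-enoate | CO/C(Cc1c(OC)cc(OC)cc1OCc1ccccc1)=C/C(=O)OC | intermediate
8 | {[(1Z,3Z)-4-[2-(benzyloxy)-4,6-dimethoxyphenyl]-1,3-dimethoxybuta-1,3-dien-1-yl]oxy}trimethylsilane (the geometry at C1 has no bearing on the product) | CO/C(O[Si](C)(C)C)=C/C(OC)=C/c1c(OC)cc(OC)cc1OCc1ccccc1 | intermediate
9 | methyl propiolate | C#CC(=O)OC | starting material
10 | methyl 3-[2-(benzyloxy)-4,6-dimethoxyphenyl]-4,6-dimethoxy-6-[(trimethylsilyl)oxy]cyclohexa-1,4-diene-1-carboxylate (racemic, both stereocentres lost on aromatisation, not isolated) | COC(=O)C1=CC(c2c(OC)cc(OC)cc2OCc2ccccc2)C(OC)=CC1(OC)O[Si](C)(C)C | intermediate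
11 | methyl 5-[2-(benzyloxy)-4,6-dimethoxyphenyl]-2-hydroxy-4-methoxybenzoate | COC(=O)c1cc(-c2c(OC)cc(OC)cc2OCc2ccccc2)c(OC)cc1O | intermediate
12 | 4-[2-(benzyloxy)-4,6-dimethoxyphenyl]-2-(hydroxymethyl)-5-methoxyphenol | OCc1cc(-c2c(OC)cc(OC)cc2OCc2ccccc2)c(OC)cc1O | intermediate
13 | 5-[2-(benzyloxy)-4,6-dimethoxyphenyl]-2-hydroxy-4-methoxybenzaldehyde | O=Cc1cc(-c2c(OC)cc(OC)cc2OCc2ccccc2)c(OC)cc1O | intermediate
14 | ethyl (2E)-3-{5-[2-(benzyloxy)-4,6-dimethoxyphenyl]-2-hydroxy-4-methoxyphenyl}prop-2-enoate (not isolated) | CCOC(=O)/C=C/c1cc(-c2c(OC)cc(OC)cc2OCc2ccccc2)c(OC)cc1O | intermediate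
15 | 6-[2-(benzyloxy)-4,6-dimethoxyphenyl]-7-methoxy-2H-chromen-2-one | O=c1ccc2cc(-c3c(OC)cc(OC)cc3OCc3ccccc3)c(OC)cc2o1 | intermediate
16 | 6-(2-hydroxy-4,6-dimethoxyphenyl)-7-methoxy-2H-chromen-2-one | O=c1ccc2cc(-c3c(OC)cc(OC)cc3O)c(OC)cc2o1 | intermediate
17 | 3-(4-methoxyphenyl)prop-2-ynoic acid | COc1ccc(cc1)C#CC(O)=O | starting material
18 | methyl 3-(4-methoxyphenyl)prop-2-ynoate | COC(=O)C#Cc1ccc(OC)cc1 | intermediate
19 | methyl (2Z)-3-[3,5-dimethoxy-2-(7-methoxy-2-oxo-2H-chromen-6-yl)phenoxy]-3-(4-methoxyphenyl)prop-2-enoate (Z isomer drawn; an E isomer would equilibrate under the acid of step 13) | COC(=O)/C=C(\Oc1cc(OC)cc(OC)c1-c1cc2ccc(=O)oc2cc1OC)c1ccc(OC)cc1 | intermediate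
20 | 5,7-dimethoxy-8-(7-methoxy-2-oxo-2H-chromen-6-yl)-2-(4-methoxyphenyl)-4H-chromen-4-one | O=c1ccc2cc(-c3c(OC)cc(OC)c4c(=O)cc(-c5ccc(OC)cc5)oc34)c(OC)cc2o1 | intermediate
21 | 5,7-dihydroxy-8-(7-hydroxy-2-oxo-2H-chromen-6-yl)-2-(4-hydroxyphenyl)-4H-chromen-4-one | O=c1ccc2cc(-c3c(O)cc(O)c4c(=O)cc(-c5ccc(O)cc5)oc34)c(O)cc2o1 | target

**Step count**

Total steps: 14. Longest linear sequence: 13 steps (steps 1 to 10 and 12 to 14); step 11 is a one-step side branch.

**Steps most likely to fail**

Step 6. The 2,6-disubstituted aryl group twists out of the diene plane and shields C4. Cycloaddition could then be outrun by hydrolysis of the ketene acetal or by open-chain Michael addition to the propiolate, or the diene could form with the aryl group pointing inward and be unable to reach the s-cis conformer. The fallback makes the biaryl bond by cross-coupling. It sets out from 2: Dakin oxidation (mCPBA, CH2Cl2) would give 2-(benzyloxy)-4,6-dimethoxyphenyl formate F1, and methanolysis (K2CO3, MeOH) would give 2-(benzyloxy)-4,6-dimethoxyphenol F2. Tf2O and pyridine would then give 2-(benzyloxy)-4,6-dimethoxyphenyl trifluoromethanesulfonate F3. Commercial methyl 5-bromo-2-hydroxy-4-methoxybenzoate would be converted by Miyaura borylation (B2pin2, Pd(dppf)Cl2, KOAc, dioxane) into methyl 2-hydroxy-4-methoxy-5-(4,4,5,5-tetramethyl-1,3,2-dioxaborolan-2-yl)benzoate F4. Suzuki–Miyaura coupling of F3 with F4 (Pd(OAc)2, SPhos, K3PO4, toluene/H2O, 100 °C) would come back to the route at 11.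

Step 12. The hindered phenoxide may add too slowly to the electron-rich, poorly electrophilic arylpropiolate, and the aryloxyacrylate, once formed, may fragment in the strong acid of step 13 before it acylates. The fallback builds the pyranone by the chalcone route and bypasses 19. It sets out from 16: chelation-directed C-acetylation ortho to the phenol (Ac2O, BF3·OEt2, 60 °C) would give 6-(3-acetyl-2-hydroxy-4,6-dimethoxyphenyl)-7-methoxy-2H-chromen-2-one F5. Claisen–Schmidt condensation with 4-methoxybenzaldehyde (KOH, EtOH, acidic work-up to reclose any opened lactone) would give (2E)-1-[2-hydroxy-4,6-dimethoxy-3-(7-methoxy-2-oxo-2H-chromen-6-yl)phenyl]-3-(4-methoxyphenyl)prop-2-en-1-one F6. Oxidative cyclisation (I2 cat., DMSO, 130 °C) would come back to the route at 20.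

Step 7. The electron-rich o-hydroxybenzyl alcohol may ionise to a quinone methide and oligomerise during work-up or on the oxidant of step 8. The fallback avoids the alcohol oxidation level. It sets out from 11: aminolysis (MeNHOMe·HCl, iPrMgCl, THF, −20 to 0 °C) would give 5-[2-(benzyloxy)-4,6-dimethoxyphenyl]-2-hydroxy-N,4-dimethoxy-N-methylbenzamide F7. Reduction (LiAlH4, THF, 0 °C), with collapse of the chelated tetrahedral intermediate on work-up, would come back to the route at 13.

**Further compounds**

F1 | step 6 | 2-(benzyloxy)-4,6-dimethoxyphenyl formate | O=COc1c(OC)cc(OC)cc1OCc1ccccc1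
F2 | step 6 | 2-(benzyloxy)-4,6-dimethoxyphenol | Oc1c(OC)cc(OC)cc1OCc1ccccc1
F3 | step 6 | 2-(benzyloxy)-4,6-dimethoxyphenyl trifluoromethanesulfonate | FC(F)(F)S(=O)(=O)Oc1c(OC)cc(OC)cc1OCc1ccccc1
F4 | step 6 | methyl 2-hydroxy-4-methoxy-5-(4,4,5,5-tetramethyl-1,3,2-dioxaborolan-2-yl)benzoate | COC(=O)c1cc(B2OC(C)(C)C(C)(C)O2)c(OC)cc1O
F5 | step 12 | 6-(3-acetyl-2-hydroxy-4,6-dimethoxyphenyl)-7-methoxy-2H-chromen-2-one | CC(=O)c1c(O)c(-c2cc3ccc(=O)oc3cc2OC)c(OC)cc1OC
F6 | step 12 | (2E)-1-[2-hydroxy-4,6-dimethoxy-3-(7-methoxy-2-oxo-2H-chromen-6-yl)phenyl]-3-(4-methoxyphenyl)prop-2-en-1-one | COc1ccc(/C=C/C(=O)c2c(O)c(-c3cc4ccc(=O)oc4cc3OC)c(OC)cc2OC)cc1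
F7 | step 7 | 5-[2-(benzyloxy)-4,6-dimethoxyphenyl]-2-hydroxy-N,4-dimethoxy-N-methylbenzamide | CON(C)C(=O)c1cc(-c2c(OC)cc(OC)cc2OCc2ccccc2)c(OC)cc1O
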